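**Retrosynthetic overview**

1. Target 19 ← bis-benzyl ether 18 (hydrogenolysis) ← 1,4-diol 17, closing the tetrahydrofuran by primary-OH activation and 5-exo-tet etherification.
2. Diol 17 ← all-trans lactone 16 (LiAlH4) ← late C–C union of lactone enolate 15 with benzylic bromide 7, anti to the ring methyl.
3. Lactone 15 ← anti-crotylation of O-benzylvanillin 12 (sets the Me and ArCH–O centres), hydroboration, oxidative lactonisation; 12 ← catechol.
4. Bromide 7 ← syringaldehyde 4 ← p-cresol (aerobic oxidation, dibromination, Cu-catalysed methoxylation).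
5. Ring order: γ-butyrolactone (step 13), opened (step 15), tetrahydrofuran (step 16).

Stereochemical reading of the SMILES: (2R,3R,4R)-2-aryl-3-methyl-4-benzyl-tetrahydrofuran, i.e. 2,3-trans and 3,4-trans (all-trans).

**Arm A: benzylic bromide 7**

Step 1
Reactants: 1 p-cresol
Product: 2 4-hydroxybenzaldehyde
Conditions: O2 (1 atm), CoCl2·6H2O (1 mol%), NaOH (3 equiv), MeOH, 60 °C
Reagents that add atoms: dioxygen, O=O
Why: Cobalt-catalysed aerobic benzylic oxidation of the p-cresolate via its quinone methide stops at the aldehyde because the phenolate aldehyde is deactivated.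

Step 2
Reactants: 2 4-hydroxybenzaldehyde
Product: 3 3,5-dibromo-4-hydroxybenzaldehyde
Conditions: Br2 (2.1 equiv), NaOAc, AcOH, rt
Reagents that add atoms: bromine, BrBr
Why: Electrophilic aromatic bromination goes to both positions ortho to OH, which are also meta to CHO.

Step 3
Reactants: 3 3,5-dibromo-4-hydroxybenzaldehyde
Product: 4 4-hydroxy-3,5-dimethoxybenzaldehyde (syringaldehyde)
Conditions: NaOMe (5 equiv), CuCl (20 mol%), DMF/MeOH, 115 °C; aq. HCl
Reagents that add atoms: sodium methoxide, [Na+].[O-]C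
Why: Ullmann-type Cu(I)-catalysed methoxylation of both aryl bromides; the aldehyde is protected as the unreactive phenolate.

Step 4
Reactants: 4 syringaldehyde
Product: 5 4-(benzyloxy)-3,5-dimethoxybenzaldehyde
Conditions: BnBr, K2CO3, DMF, 60 °C
Reagents that add atoms: benzyl bromide, BrCc1ccccc1
Why: Williamson etherification of the only acidic OH.

Step 5
Reactants: 5 4-(benzyloxy)-3,5-dimethoxybenzaldehyde
Product: 6 [4-(benzyloxy)-3,5-dimethoxyphenyl]methanol
Conditions: NaBH4, MeOH/THF, 0 °C
Reagents that add atoms: none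
Why: Chemoselective hydride reduction of the aldehyde.

Step 6
Reactants: 6 [4-(benzyloxy)-3,5-dimethoxyphenyl]methanol
Product: 7 2-(benzyloxy)-5-(bromomethyl)-1,3-dimethoxybenzene
Conditions: PBr3 (0.4 equiv), CH2Cl2, 0 °C; use immediately
Reagents that add atoms: phosphorus tribromide, BrP(Br)Br
Why: SN2 bromination of the benzylic alcohol; aryl benzyl and methyl ethers survive cold PBr3.

**Arm B: lactone 15**

Step 7
Reactants: 8 catechol
Product: 9 2-methoxyphenol (guaiacol)
Conditions: MeI (1.0 equiv), K2CO3 (1.0 equiv), acetone, reflux; separate from veratrole by NaOH extraction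
Reagents that add atoms: iodomethane, CI
Why: Williamson mono-O-methylation under stoichiometric control; the phenolic mono-ether is separated from the neutral diether by base extraction.

Step 8
Reactants: 9 guaiacol
Product: 10 4-bromo-2-methoxyphenol
Conditions: NBS (1.0 equiv), MeCN, 0 °C
Reagents that add atoms: N-bromosuccinimide, O=C1CCC(=O)N1Br
Why: Electrophilic aromatic bromination para to the free OH, the stronger director.

Step 9
Reactants: 10 4-bromo-2-methoxyphenol
Product: 11 1-(benzyloxy)-4-bromo-2-methoxybenzene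
Conditions: BnBr, K2CO3, DMF, rt
Reagents that add atoms: benzyl bromide, BrCc1ccccc1
Why: Williamson etherification.

Step 10
Reactants: 11 1-(benzyloxy)-4-bromo-2-methoxybenzene
Product: 12 4-(benzyloxy)-3-methoxybenzaldehyde
Conditions: n-BuLi, THF, −78 °C; then DMF, −78 °C → rt; aq. NH4Cl
Reagents that add atoms: N,N-dimethylformamide, CN(C)C=O
Why: Br–Li exchange followed by Bouveault formylation; exchange at −78 °C outruns benzylic deprotonation.

Step 11
Reactants: 12 4-(benzyloxy)-3-methoxybenzaldehyde
Product: 13 (1R,2R)-1-[4-(benzyloxy)-3-methoxyphenyl]-2-methylbut-3-en-1-ol (anti)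
Conditions: (E)-crotyl-B(Ipc)2 [from (E)-but-2-ene, n-BuLi/KOtBu, (+)-Ipc2BOMe (ex (−)-α-pinene), BF3·OEt2], THF, −78 °C; then NaOH, H2O2
Reagents that add atoms: (E)-crotyldiisopinocampheylborane made in situ from (E)-but-2-ene (C/C=C/C); C/C=C/CB(C1CC2CC(C2(C)C)C1C)C1CC2CC(C2(C)C)C1C
Why: Brown asymmetric crotylboration through a closed chair transition state: the (E)-crotyl geometry gives anti, and the Ipc ligands from (−)-α-pinene direct Re-face attack on the aryl aldehyde, giving (1R,2R).

Step 12
Reactants: 13 (1R,2R)-homoallylic alcohol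
Product: 14 (1R,2R)-1-[4-(benzyloxy)-3-methoxyphenyl]-2-methylbutane-1,4-diol
Conditions: 9-BBN (2.5 equiv), THF, 0 °C → rt; then aq. NaOH, H2O2, 0 °C → rt
Reagents that add atoms: hydrogen peroxide, OO
Why: Anti-Markovnikov hydroboration–oxidation of the terminal alkene; neither stereocentre is touched.

Step 13
Reactants: 14 (1R,2R)-1,4-diol
Product: 15 (4R,5R)-5-[4-(benzyloxy)-3-methoxyphenyl]-4-methyldihydrofuran-2(3H)-one (trans)
Conditions: TEMPO (20 mol%), PhI(OAc)2 (2.5 equiv), CH2Cl2, rt; recrystallise to upgrade ee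
Reagents that add atoms: none
Why: TEMPO/PhI(OAc)2 oxidative lactonisation: the primary OH is oxidised first, the aldehyde is trapped as the lactol by the benzylic OH and oxidised on to the lactone, with both stereocentres retained.

**Union and endgame**

Step 14
Reactants: 15 trans-lactone; 7 benzylic bromide
Product: 16 (3R,4R,5R)-3-[4-(benzyloxy)-3,5-dimethoxybenzyl]-5-[4-(benzyloxy)-3-methoxyphenyl]-4-methyldihydrofuran-2(3H)-one (all-trans)
Conditions: LDA (1.05 equiv), THF, −78 °C; then 7 (1.1 equiv), DMPU, −78 → −30 °C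
Reagents that add atoms: none (both partners are numbered reactants)
Why: SN2 alkylation of the lactone enolate; the bromide approaches anti to the adjacent C4 methyl, setting C3 as R (3,4-trans), which is also the thermodynamic epimer.

Step 15
Reactants: 16 all-trans lactone
Product: 17 (1R,2R,3R)-1-[4-(benzyloxy)-3-methoxyphenyl]-3-[4-(benzyloxy)-3,5-dimethoxybenzyl]-2-methylbutane-1,4-diol
Conditions: LiAlH4, THF, 0 °C
Reagents that add atoms: none
Why: Hydride reduction of the lactone to the 1,4-diol is faster than enolisation, so the α-centre is not epimerised.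

Step 16
Reactants: 17 (1R,2R,3R)-diol
Product: 18 (2R,3R,4R)-2-[4-(benzyloxy)-3-methoxyphenyl]-4-[4-(benzyloxy)-3,5-dimethoxybenzyl]-3-methyltetrahydrofuran
Conditions: MsCl (1.05 equiv), Et3N, CH2Cl2, −10 °C → rt
Reagents that add atoms: none (mesylate is lost)
Why: Selective mesylation of the primary OH and intramolecular Williamson etherification (5-exo-tet) by the benzylic OH retains C2 as R; base-only conditions avoid Friedel–Crafts aryltetralin formation, and any benzylic SN1 leakage also leads to the favoured all-trans ring.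

Step 17
Reactants: 18 bis-benzyl ether
Product: 19 target, 4-{[(3R,4R,5R)-5-(4-hydroxy-3-methoxyphenyl)-4-methyltetrahydrofuran-3-yl]methyl}-2,6-dimethoxyphenol
Conditions: H2 (1 atm), 10% Pd/C, EtOAc, rt; stop at complete debenzylation
Reagents that add atoms: none
Why: Pd-catalysed hydrogenolysis of the two aryl benzyl ethers is faster than cleavage of the cyclic benzylic C2–O bond in EtOAc at 1 atm.

**Compound list**

1 | p-cresol | Cc1ccc(O)cc1 | starting material
2 | 4-hydroxybenzaldehyde | O=Cc1ccc(O)cc1 | intermediate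
3 | 3,5-dibromo-4-hydroxybenzaldehyde | O=Cc1cc(Br)c(O)c(Br)c1 | intermediate
4 | 4-hydroxy-3,5-dimethoxybenzaldehyde | COc1cc(C=O)cc(OC)c1O | intermediate
5 | 4-(benzyloxy)-3,5-dimethoxybenzaldehyde | COc1cc(C=O)cc(OC)c1OCc1ccccc1 | intermediate
6 | [4-(benzyloxy)-3,5-dimethoxyphenyl]methanol | COc1cc(CO)cc(OC)c1OCc1ccccc1 | intermediate
7 | 2-(benzyloxy)-5-(bromomethyl)-1,3-dimethoxybenzene | COc1cc(CBr)cc(OC)c1OCc1ccccc1 | intermediate
8 | catechol | Oc1ccccc1O | starting material
9 | 2-methoxyphenol | COc1ccccc1O | intermediate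
10 | 4-bromo-2-methoxyphenol | COc1cc(Br)ccc1O | intermediate
11 | 1-(benzyloxy)-4-bromo-2-methoxybenzene | COc1cc(Br)ccc1OCc1ccccc1 | intermediate
12 | 4-(benzyloxy)-3-methoxybenzaldehyde | COc1cc(C=O)ccc1OCc1ccccc1 | intermediate
13 | (1R,2R)-1-[4-(benzyloxy)-3-methoxyphenyl]-2-methylbut-3-en-1-ol | COc1cc([C@H](O)[C@H](C)C=C)ccc1OCc1ccccc1 | intermediate
14 | (1R,2R)-1-[4-(benzyloxy)-3-methoxyphenyl]-2-methylbutane-1,4-diol | COc1cc([C@H](O)[C@H](C)CCO)ccc1OCc1ccccc1 | intermediate
15 | (4R,5R)-5-[4-(benzyloxy)-3-methoxyphenyl]-4-methyldihydrofuran-2(3H)-one | COc1cc([C@@H]2OC(=O)C[C@H]2C)ccc1OCc1ccccc1 | intermediate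
16 | (3R,4R,5R)-3-[4-(benzyloxy)-3,5-dimethoxybenzyl]-5-[4-(benzyloxy)-3-methoxyphenyl]-4-methyldihydrofuran-2(3H)-one | COc1cc([C@@H]2OC(=O)[C@H](Cc3cc(OC)c(OCc4ccccc4)c(OC)c3)[C@H]2C)ccc1OCc1ccccc1 | intermediate
17 | (1R,2R,3R)-1-[4-(benzyloxy)-3-methoxyphenyl]-3-[4-(benzyloxy)-3,5-dimethoxybenzyl]-2-methylbutane-1,4-diol | COc1cc([C@H](O)[C@H](C)[C@H](CO)Cc2cc(OC)c(OCc3ccccc3)c(OC)c2)ccc1OCc1ccccc1 | intermediate
18 | (2R,3R,4R)-2-[4-(benzyloxy)-3-methoxyphenyl]-4-[4-(benzyloxy)-3,5-dimethoxybenzyl]-3-methyltetrahydrofuran | COc1cc([C@@H]2OC[C@H](Cc3cc(OC)c(OCc4ccccc4)c(OC)c3)[C@H]2C)ccc1OCc1ccccc1 | intermediate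
19 | 4-{[(3R,4R,5R)-5-(4-hydroxy-3-methoxyphenyl)-4-methyltetrahydrofuran-3-yl]methyl}-2,6-dimethoxyphenol | COc1cc([C@@H]2OC[C@H](Cc3cc(OC)c(O)c(OC)c3)[C@H]2C)ccc1O | target

**Totals**

Total step count: 17.
Longest linear sequence: 11 steps (catechol 8 → 19, steps 7–17). The other arm is 6 steps to bromide 7 (10 steps from p-cresol to 19).

**Three steps most likely to fail, with fallbacks**

1. Step 13 (oxidative lactonisation). The electron-rich benzylic secondary OH may be oxidised to the aryl ketone in competition with the primary OH. Fallback: keep the benzylic oxygen masked. TBS-protect 13, hydroborate, oxidise the primary alcohol to the carboxylic acid (TEMPO/NaOCl then NaClO2), then desilylate with TBAF and lactonise under mild acid, so the benzylic oxygen never meets an oxidant.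

2. Step 14 (enolate benzylation). Bromide 7 is labile, and dialkylation or modest trans selectivity is possible. Fallback: replace the SN2 step by an aldol route. Add the enolate of 15 to aldehyde 5, dehydrate (MsCl/Et3N then DBU) to the α-benzylidene lactone, reduce the conjugated alkene with NiCl2/NaBH4, and equilibrate with DBU to the all-trans lactone 16. This also removes steps 5–6.

3. Step 17 (hydrogenolysis). Over-reduction can cleave the cyclic benzylic C2–O bond and open the ring. Fallback: change the protecting-group plan. Carry both phenols as TIPS ethers (TIPSCl/imidazole in steps 4 and 9; tolerated by BuLi, LDA, LiAlH4 and MsCl/Et3N) and finish with TBAF.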